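**Retrosynthetic overview**

1. The strategy rests on the quaternary C2 of the 2H-chromene (pyran ring O1–C2–C3–C4–C4a–C8a): it carries O1, a methyl group and the C1' methylene that leads into the E C2'=C3' alkene. O1–C2 and C1'–C2' are cut together, back to ortho-(3-methylbut-3-enyl)phenol 10 and methyl acrylate 11 (enantioselective domino Wacker–Heck).
2. Target 21 comes from tris-SEM ketone 20 by fluoride; 20 comes from aryl bromide 15 and vinyl carbinol 18 by a Heck–isomerisation that forms the C5–CH2 bond and the ketone at once.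
3. Bromide 15 comes from chroman enoate 12 by DDQ dehydrogenation (C3=C4) and double CH3MgBr addition (C4' carbinol).
4. Phenol 10 comes from 4-bromo-2-fluorophenol: SEM ether, lithiation–formylation between F and Br, displacement of F by allyl alcohol, reduction, Appel bromination, methallyl Grignard coupling, deallylation. An allyl ether is used for the future O1 because it is removed with zerovalent palladium under neutral conditions.
5. Ring order: both benzene rings are bought; the pyran ring is the only ring made (step 8) and is dehydrogenated in step 9.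

Key step: step 8

Assumption: the ligand enantiomer in step 8 is assigned by analogy with 2-methylchromans of the same spatial arrangement from this reaction class; if the sense proves opposite, the mirror-image ligand is used and nothing else changes.

SEM = 2-(trimethylsilyl)ethoxymethyl, CH2OCH2CH2Si(CH3)3.

**Route**

Step 1
Reactants: 1 4-bromo-2-fluorophenol
Product: 2 4-bromo-2-fluoro-1-(SEM-oxy)benzene
Conditions: NaH, THF, 0 °C; SEMCl, 0 °C to rt
Reagents that add atoms: 2-(trimethylsilyl)ethoxymethyl chloride (SEMCl), ClCOCC[Si](C)(C)C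
Why: Williamson-type O-alkylation of the sodium phenoxide by the chloromethyl ether gives the SEM acetal, which should withstand the lithium amide, alkoxide, hydride, Grignard, DDQ and palladium steps that follow and is removed by fluoride at the end.

Step 2
Reactants: 2 4-bromo-2-fluoro-1-(SEM-oxy)benzene
Product: 4 6-bromo-2-fluoro-3-(SEM-oxy)benzaldehyde, via aryllithium 3 (not isolated)
Conditions: LiN(i-Pr)2, THF, −78 °C; DMF, −78 °C; aqueous quench
Reagents that add atoms: N,N-dimethylformamide, CN(C)C=O (formyl group); lithium diisopropylamide, [Li+].CC(C)[N-]C(C)C (lithium of 3 only)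
Why: Directed ortho-lithiation removes the ring proton flanked by fluorine and bromine, the most acidic one, at a temperature low enough to hold back aryne formation and halogen migration, and formylation of the aryllithium with DMF places the one-carbon handle between the two halogens.

Step 3
Reactants: 4 6-bromo-2-fluoro-3-(SEM-oxy)benzaldehyde
Product: 5 2-(allyloxy)-6-bromo-3-(SEM-oxy)benzaldehyde
Conditions: allyl alcohol, K2CO3, DMF, 60 °C
Reagents that add atoms: allyl alcohol, C=CCO
Why: Nucleophilic aromatic substitution by addition–elimination: the ortho formyl group activates the ring and fluoride is a far better nucleofuge than the bromide that is also ortho to CHO, so allyloxide should replace only F and deliver the future O1 in masked form.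

Step 4
Reactants: 5 2-(allyloxy)-6-bromo-3-(SEM-oxy)benzaldehyde
Product: 6 [2-(allyloxy)-6-bromo-3-(SEM-oxy)phenyl]methanol
Conditions: NaBH4, MeOH/THF, 0 °C
Reagents that add atoms: none
Why: Borohydride reduction of the aryl aldehyde gives the benzylic alcohol and leaves the aryl bromide, the allyl ether and the SEM acetal untouched.

Step 5
Reactants: 6 [2-(allyloxy)-6-bromo-3-(SEM-oxy)phenyl]methanol
Product: 7 2-(allyloxy)-4-bromo-3-(bromomethyl)-1-(SEM-oxy)benzene
Conditions: CBr4, PPh3, CH2Cl2, 0 °C
Reagents that add atoms: carbon tetrabromide, BrC(Br)(Br)Br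
Why: Appel reaction: bromide displaces the alkoxyphosphonium ion under neutral conditions, which the acid-labile SEM acetal and the allyl ether tolerate.

Step 6
Reactants: 7 2-(allyloxy)-4-bromo-3-(bromomethyl)-1-(SEM-oxy)benzene; 8 (2-methylprop-2-enyl)magnesium chloride, CH2=C(CH3)CH2MgCl, commercial THF solution
Product: 9 2-(allyloxy)-4-bromo-3-(3-methylbut-3-enyl)-1-(SEM-oxy)benzene
Conditions: 8 (1.5 equiv), THF, −20 °C to rt
Reagents that add atoms: none
Why: SN2 coupling of an allylic Grignard reagent with a benzylic bromide; both termini of the methallyl nucleophile give the same 3-methylbut-3-enyl chain, and the aryl bromide should not exchange with an allylmagnesium reagent at this temperature.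

Step 7
Reactants: 9 2-(allyloxy)-4-bromo-3-(3-methylbut-3-enyl)-1-(SEM-oxy)benzene
Product: 10 3-bromo-2-(3-methylbut-3-enyl)-6-(SEM-oxy)phenol
Conditions: Pd(PPh3)4 (3 mol %), morpholine, THF, rt
Reagents that add atoms: none
Why: Tsuji–Trost deallylation: zerovalent palladium ionises the aryl allyl ether to a π-allyl complex that morpholine intercepts, freeing the phenol at room temperature under neutral conditions, where the C–Br bond, the SEM acetal and the unactivated 1,1-disubstituted alkene should not react.

Step 8
Reactants: 10 3-bromo-2-(3-methylbut-3-enyl)-6-(SEM-oxy)phenol; 11 methyl acrylate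
Product: 12 methyl (2E)-4-[(2S)-5-bromo-2-methyl-8-(SEM-oxy)-3,4-dihydro-2H-chromen-2-yl]but-2-enoate
Conditions: Pd(OCOCF3)2 (10 mol %), (S)-2,2'-bis[(4S)-4-benzyl-4,5-dihydrooxazol-2-yl]-1,1'-binaphthyl (40 mol %), p-benzoquinone (4 equiv), 11 (5 equiv), CH2Cl2, rt, 3–4 d
Reagents that add atoms: none
Why: The bis(oxazoline) complex of Pd(OCOCF3)2 (divalent palladium) binds the 1,1-disubstituted alkene of 10, and the phenol oxygen adds to its inner carbon, closing the pyran ring by 6-exo-trig oxypalladation and forming O1–C2. The alkylpalladium so formed is primary and bound to the fully substituted C2, so β-hydride elimination is impossible and it persists until methyl acrylate inserts (C1'–C2'); syn β-hydride elimination then releases the E-enoate, and p-benzoquinone reoxidises the zerovalent palladium. This is the enantioselective domino Wacker–Heck reaction known for ortho-(3-methylbut-3-enyl)phenols with substituted ortho positions, of which 10 is a close steric analogue. C2 is the only new stereocentre and is set by the ligand (biaryl axis plus oxazoline centres) through selection of one alkene face in the oxypalladation; (S)-12 has the spatial arrangement of the target. The step also needs chemoselectivity: the ortho-substituted aryl bromide should not undergo oxidative addition at room temperature in the absence of phosphine while the quinone keeps zerovalent palladium scarce, O1 is the only free phenol, and the excess of acrylate should outcompete a second molecule of 10.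

Step 9
Reactants: 12 methyl (2E)-4-[(2S)-5-bromo-2-methyl-8-(SEM-oxy)-3,4-dihydro-2H-chromen-2-yl]but-2-enoate
Product: 13 methyl (2E)-4-[(2R)-5-bromo-2-methyl-8-(SEM-oxy)-2H-chromen-2-yl]but-2-enoate
Conditions: DDQ (2 equiv), 1,4-dioxane, 90 °C, dark
Reagents that add atoms: none
Why: DDQ dehydrogenation of a chroman to a 2H-chromene: hydride abstraction at benzylic C4 gives a cation stabilised by O1 through C8a, loss of a proton from C3 installs C3=C4, and because C2 is quaternary its configuration cannot be touched (the descriptor changes from S to R only because C3 now outranks C1').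

Step 10
Reactants: 13 methyl (2E)-4-[(2R)-5-bromo-2-methyl-8-(SEM-oxy)-2H-chromen-2-yl]but-2-enoate
Product: 15 (3E)-5-[(2R)-5-bromo-2-methyl-8-(SEM-oxy)-2H-chromen-2-yl]-2-methylpent-3-en-2-ol, via methyl ketone 14 (not isolated)
Conditions: CH3MgBr (4 equiv), THF, −40 to 0 °C
Reagents that add atoms: methylmagnesium bromide, C[Mg]Br
Why: Double Grignard addition to the ester: the first addition and loss of methoxide give enone 14, which should take the second methyl group at the carbonyl carbon (methylmagnesium halides without copper favour 1,2-addition) to give the tertiary allylic alcohol with the E alkene and the aryl bromide intact.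

Step 11
Reactants: 16 2,4-dihydroxybenzaldehyde
Product: 17 2,4-bis(SEM-oxy)benzaldehyde
Conditions: NaH (2.4 equiv), DMF, 0 °C; SEMCl (2.4 equiv), 0 °C to rt
Reagents that add atoms: 2-(trimethylsilyl)ethoxymethyl chloride (SEMCl), ClCOCC[Si](C)(C)C
Why: Williamson-type double O-alkylation of the phenoxides masks both phenols as SEM ethers, so that all three phenol protecting groups of the coupled product fall in one fluoride step.

Step 12
Reactants: 17 2,4-bis(SEM-oxy)benzaldehyde
Product: 18 1-[2,4-bis(SEM-oxy)phenyl]prop-2-en-1-ol (racemic)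
Conditions: CH2=CHMgBr, THF, −78 to 0 °C
Reagents that add atoms: vinylmagnesium bromide, C=C[Mg]Br
Why: 1,2-Addition of the vinyl Grignard reagent to the aldehyde gives the secondary allylic alcohol, made racemic because its carbinol centre becomes the ketone carbon in step 13.

Step 13
Reactants: 15 (3E)-5-[(2R)-5-bromo-2-methyl-8-(SEM-oxy)-2H-chromen-2-yl]-2-methylpent-3-en-2-ol; 18 1-[2,4-bis(SEM-oxy)phenyl]prop-2-en-1-ol
Product: 20 1-[2,4-bis(SEM-oxy)phenyl]-3-{(2R)-2-[(2E)-4-hydroxy-4-methylpent-2-enyl]-2-methyl-8-(SEM-oxy)-2H-chromen-5-yl}propan-1-one, via enol 19 (not isolated)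
Conditions: Pd(OAc)2 (10 mol %), P(o-tol)3, Bu4NCl, NaHCO3, 18 (2 equiv), DMF, 80 °C, dark
Reagents that add atoms: none
Why: Heck reaction of an aryl bromide with a secondary allylic alcohol (Heck–isomerisation): the aryl group adds to the terminal carbon, β-hydride elimination towards the carbinol C–H gives enol 19, and tautomerisation delivers the saturated aryl ketone directly, the terminal vinyl group of 18 being far more reactive than the disubstituted C3=C4 and C2'=C3' alkenes of 15.

Step 14
Reactants: 20 1-[2,4-bis(SEM-oxy)phenyl]-3-{(2R)-2-[(2E)-4-hydroxy-4-methylpent-2-enyl]-2-methyl-8-(SEM-oxy)-2H-chromen-5-yl}propan-1-one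
Product: 21 1-(2,4-dihydroxyphenyl)-3-{(2R)-8-hydroxy-2-[(2E)-4-hydroxy-4-methylpent-2-enyl]-2-methyl-2H-chromen-5-yl}propan-1-one (CNP0311864.1)
Conditions: Bu4NF (excess), THF/DMPU, 4 Å MS, 50 °C, dark
Reagents that add atoms: none
Why: Fluoride attacks silicon and each SEM group fragments by β-elimination to fluorotrimethylsilane, ethene and formaldehyde with release of the phenoxide, under basic, non-ionising conditions that should spare the tertiary allylic alcohol, the 2H-chromene and the C2 centre.

**Compound list**

1 | 4-bromo-2-fluorophenol | Oc1ccc(Br)cc1F | starting material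
2 | 4-bromo-2-fluoro-1-(SEM-oxy)benzene | C[Si](C)(C)CCOCOc1ccc(Br)cc1F | intermediate
3 | [6-bromo-2-fluoro-3-(SEM-oxy)phenyl]lithium | [Li]c1c(Br)ccc(OCOCC[Si](C)(C)C)c1F | intermediate (not isolated)
4 | 6-bromo-2-fluoro-3-(SEM-oxy)benzaldehyde | O=Cc1c(Br)ccc(OCOCC[Si](C)(C)C)c1F | intermediate
5 | 2-(allyloxy)-6-bromo-3-(SEM-oxy)benzaldehyde | O=Cc1c(Br)ccc(OCOCC[Si](C)(C)C)c1OCC=C | intermediate
6 | [2-(allyloxy)-6-bromo-3-(SEM-oxy)phenyl]methanol | OCc1c(Br)ccc(OCOCC[Si](C)(C)C)c1OCC=C | intermediate
7 | 2-(allyloxy)-4-bromo-3-(bromomethyl)-1-(SEM-oxy)benzene | BrCc1c(Br)ccc(OCOCC[Si](C)(C)C)c1OCC=C | intermediate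
8 | (2-methylprop-2-enyl)magnesium chloride | C=C(C)C[Mg]Cl | starting material
9 | 2-(allyloxy)-4-bromo-3-(3-methylbut-3-enyl)-1-(SEM-oxy)benzene | C=C(C)CCc1c(Br)ccc(OCOCC[Si](C)(C)C)c1OCC=C | intermediate
10 | 3-bromo-2-(3-methylbut-3-enyl)-6-(SEM-oxy)phenol | C=C(C)CCc1c(Br)ccc(OCOCC[Si](C)(C)C)c1O | intermediate
11 | methyl acrylate | C=CC(=O)OC | starting material
12 | methyl (2E)-4-[(2S)-5-bromo-2-methyl-8-(SEM-oxy)-3,4-dihydro-2H-chromen-2-yl]but-2-enoate | COC(=O)/C=C/C[C@]1(C)CCc2c(Br)ccc(OCOCC[Si](C)(C)C)c2O1 | intermediate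
13 | methyl (2E)-4-[(2R)-5-bromo-2-methyl-8-(SEM-oxy)-2H-chromen-2-yl]but-2-enoate | COC(=O)/C=C/C[C@]1(C)C=Cc2c(Br)ccc(OCOCC[Si](C)(C)C)c2O1 | intermediate
14 | (3E)-5-[(2R)-5-bromo-2-methyl-8-(SEM-oxy)-2H-chromen-2-yl]pent-3-en-2-one | CC(=O)/C=C/C[C@]1(C)C=Cc2c(Br)ccc(OCOCC[Si](C)(C)C)c2O1 | intermediate (not isolated)
15 | (3E)-5-[(2R)-5-bromo-2-methyl-8-(SEM-oxy)-2H-chromen-2-yl]-2-methylpent-3-en-2-ol | CC(C)(O)/C=C/C[C@]1(C)C=Cc2c(Br)ccc(OCOCC[Si](C)(C)C)c2O1 | intermediate
16 | 2,4-dihydroxybenzaldehyde | O=Cc1ccc(O)cc1O | starting material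
17 | 2,4-bis(SEM-oxy)benzaldehyde | O=Cc1ccc(OCOCC[Si](C)(C)C)cc1OCOCC[Si](C)(C)C | intermediate
18 | 1-[2,4-bis(SEM-oxy)phenyl]prop-2-en-1-ol (racemic) | C=CC(O)c1ccc(OCOCC[Si](C)(C)C)cc1OCOCC[Si](C)(C)C | intermediate
19 | 1-[2,4-bis(SEM-oxy)phenyl]-3-{(2R)-2-[(2E)-4-hydroxy-4-methylpent-2-enyl]-2-methyl-8-(SEM-oxy)-2H-chromen-5-yl}prop-1-en-1-ol (enol, geometry open) | CC(C)(O)/C=C/C[C@]1(C)C=Cc2c(CC=C(O)c3ccc(OCOCC[Si](C)(C)C)cc3OCOCC[Si](C)(C)C)ccc(OCOCC[Si](C)(C)C)c2O1 | intermediate (not isolated)
20 | 1-[2,4-bis(SEM-oxy)phenyl]-3-{(2R)-2-[(2E)-4-hydroxy-4-methylpent-2-enyl]-2-methyl-8-(SEM-oxy)-2H-chromen-5-yl}propan-1-one | CC(C)(O)/C=C/C[C@]1(C)C=Cc2c(CCC(=O)c3ccc(OCOCC[Si](C)(C)C)cc3OCOCC[Si](C)(C)C)ccc(OCOCC[Si](C)(C)C)c2O1 | intermediate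
21 | 1-(2,4-dihydroxyphenyl)-3-{(2R)-8-hydroxy-2-[(2E)-4-hydroxy-4-methylpent-2-enyl]-2-methyl-2H-chromen-5-yl}propan-1-one | CC(C)(O)/C=C/C[C@]1(C)C=Cc2c(CCC(=O)c3ccc(O)cc3O)ccc(O)c2O1 | target

**Step count and risk**

Total steps: 14. Longest linear sequence: 12 (steps 1–10, 13, 14); the carbinol branch is 2 steps (11, 12).

Steps most likely to fail:

1. Step 8. On this ortho-alkoxy, ortho'-bromo pattern the neopentyl alkylpalladium may be captured by acrylate too slowly, so that catalyst decay and acid-promoted racemic hydroalkoxylation of the alkene compete, or face selection may be insufficient. The fallback sets out from 10 and comes back at 12. The oxypalladation is run with the same Pd(OCOCF3)2/ligand/p-benzoquinone system under CO (1 atm) in MeOH, where CO insertion and methanolysis should intercept the alkylpalladium much faster (domino Wacker–carbonylation). This should give methyl 2-[(2S)-5-bromo-2-methyl-8-(SEM-oxy)chroman-2-yl]acetate F1. Reduction with i-Bu2AlH at −78 °C would give [(2S)-5-bromo-2-methyl-8-(SEM-oxy)chroman-2-yl]acetaldehyde F2, and Horner–Wadsworth–Emmons olefination with trimethyl phosphonoacetate and NaH would give E-enoate 12.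

2. Step 9. Hydride abstraction at C4 may be sluggish because the C5 bromine lowers the electron density of the ring and crowds the peri position; prolonged heating with DDQ could then erode the SEM acetal or, through slow thermal ring opening of the chromene, the C2 configuration. The fallback sets out from 12 and comes back at 13. Wohl–Ziegler bromination with NBS and AIBN in PhCF3 at 80 °C should favour the benzylic C4–H over the ester-deactivated, neopentyl C1'–H and give methyl (2E)-4-[4,5-dibromo-2-methyl-8-(SEM-oxy)chroman-2-yl]but-2-enoate F3 (C2 as in 12, both C4 epimers). E2 elimination with DBU in THF at rt would then give 13.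

3. Step 13. Oxidative addition into the electron-rich, ortho-substituted C5–Br bond may be slow at a temperature that is safe for the chromene, β-hydride elimination may run towards the benzylic CH2 and give the diaryl allylic alcohol, and palladium hydride may isomerise 18 to the propiophenone. The fallback sets out from 18 and 15 and comes back at 20. Carbinol 18 is oxidised with MnO2 to 1-[2,4-bis(SEM-oxy)phenyl]prop-2-en-1-one F4. An ordinary Heck reaction of 15 with this enone (Pd(OAc)2, P(o-tol)3, NaHCO3, DMF, 80 °C), in which only one direction of β-hydride elimination exists, should give the (E)-chalcone F5, (2E)-1-[2,4-bis(SEM-oxy)phenyl]-3-{(2R)-2-[(2E)-4-hydroxy-4-methylpent-2-enyl]-2-methyl-8-(SEM-oxy)-2H-chromen-5-yl}prop-2-en-1-one. Conjugate reduction of the enone C=C with [(Ph3P)CuH]6, which leaves isolated and styrene-type alkenes alone, would give 20.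

**Further compounds**

F1 | step 8 | methyl 2-[(2S)-5-bromo-2-methyl-8-(SEM-oxy)chroman-2-yl]acetate | COC(=O)C[C@]1(C)CCc2c(Br)ccc(OCOCC[Si](C)(C)C)c2O1
F2 | step 8 | [(2S)-5-bromo-2-methyl-8-(SEM-oxy)chroman-2-yl]acetaldehyde | O=CC[C@]1(C)CCc2c(Br)ccc(OCOCC[Si](C)(C)C)c2O1
F3 | step 9 | methyl (2E)-4-[4,5-dibromo-2-methyl-8-(SEM-oxy)chroman-2-yl]but-2-enoate (C2 as in 12, both C4 epimers) | COC(=O)/C=C/C[C@]1(C)CC(Br)c2c(Br)ccc(OCOCC[Si](C)(C)C)c2O1
F4 | step 13 | 1-[2,4-bis(SEM-oxy)phenyl]prop-2-en-1-one | C=CC(=O)c1ccc(OCOCC[Si](C)(C)C)cc1OCOCC[Si](C)(C)C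
F5 | step 13 | (2E)-1-[2,4-bis(SEM-oxy)phenyl]-3-{(2R)-2-[(2E)-4-hydroxy-4-methylpent-2-enyl]-2-methyl-8-(SEM-oxy)-2H-chromen-5-yl}prop-2-en-1-one | CC(C)(O)/C=C/C[C@]1(C)C=Cc2c(/C=C/C(=O)c3ccc(OCOCC[Si](C)(C)C)cc3OCOCC[Si](C)(C)C)ccc(OCOCC[Si](C)(C)C)c2O1
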